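**Retrosynthetic overview** (side-chain carbons are numbered C1'–C32' outward from chroman C2)

1. Last skeletal bond: C22'–C23'. It is made together with the C24' methyl branch and the E-C23'=C24' olefin in one flask, by methylalumination of the C13 dienyne 26 and alkenyl–alkyl cross-coupling with the homoallylic iodide 23 (three components: 26, AlMe3, 23).
2. Enabling feature: C23'=C24'(CH3) is a trisubstituted E-olefin whose vinylic CH (C23') sits on an sp3 CH2 (C22'). This 2-methylalk-1-enyl group on a primary carbon is the imprint of syn CH3–metal addition to a terminal alkyne (C23'≡C24'), and it lies 22 carbons from the chroman ring, so the union raises no stereocontrol issue at C2.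
3. Iodide 23: C5'–C6' by alkylation of the ω-homologated geranylgeranyl sulfone 19 (C6'–C22') with allylic bromide 11, then desulfonylation. The C21'/C22' terminus comes from SeO2 oxidation, methylenation and hydroboration of geranylgeranyl phenyl sulfone.
4. Chroman 9: (R)-linalool supplies C2 (the only stereocentre), its methyl, O1, C3, C4 and C1'–C5'. B-alkyl Suzuki coupling to bromo-iodoarene 5 forms C4–C4a, then Pd-catalysed O-arylation forms O1–C8a.
5. Ring order: the benzene ring is bought (4-amino-2,3-dimethylphenol); the dihydropyran ring is the only ring formed (step 5); the chain is assembled afterwards and the phenol is unveiled last.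

Key step: step 16

Assumption: commercial (R)-(−)-linalool of high enantiomeric purity, all-E geranylgeraniol and E-geranyl bromide are used as isomerically pure materials; no step touches C2 after step 4, so the enantiomeric purity of the target equals that of the linalool.

**Route**

Step 1
Reactants: 1 4-amino-2,3-dimethylphenol
Product: 2 2,3-dimethyl-4-(triisopropylsilyloxy)aniline
Conditions: i-Pr3SiCl, imidazole, DMF, 0 °C → rt
Reagents that add atoms: chlorotriisopropylsilane, CC(C)[Si](Cl)(C(C)C)C(C)C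
Why: Silyl protection of a phenol with a bulky silyl chloride and imidazole is O-selective beside the aniline nitrogen, and the aryl TIPS ether should survive every later base, hydride and Pd step.

Step 2
Reactants: 2 2,3-dimethyl-4-(triisopropylsilyloxy)aniline
Product: 3 6-iodo-2,3-dimethyl-4-(triisopropylsilyloxy)aniline
Conditions: N-iodosuccinimide, MeCN, 0 °C, dark
Reagents that add atoms: N-iodosuccinimide, O=C1CCC(=O)N1I
Why: Electrophilic aromatic iodination of an aniline with the para position blocked should go to C6, the only free position ortho to NH2, which becomes C4a.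

Step 3
Reactants: 3 6-iodo-2,3-dimethyl-4-(triisopropylsilyloxy)aniline
Product: 5 (4-bromo-5-iodo-2,3-dimethylphenoxy)triisopropylsilane, via arenediazonium bromide 4 (not isolated)
Conditions: t-BuONO, CuBr2, MeCN, 0 → 60 °C
Reagents that add atoms: CuBr2 (copper dibromide), [Cu+2].[Br-].[Br-]
Why: Non-aqueous Sandmeyer bromination (alkyl nitrite/CuBr2) replaces NH2 by Br through the diazonium salt without touching the C–I bond or the silyl ether, placing bromine on the future C8a next to the iodine on the future C4a.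

Step 4
Reactants: 5 (4-bromo-5-iodo-2,3-dimethylphenoxy)triisopropylsilane; 6 (R)-linalool
Product: 8 (3R)-1-[2-bromo-3,4-dimethyl-5-(triisopropylsilyloxy)phenyl]-3,7-dimethyloct-6-en-3-ol, via B-alkyl-9-BBN adduct 7 (not isolated)
Conditions: 6, 9-BBN-H (2.2 equiv B–H), THF, 0 °C → rt; then 5, Pd(dppf)Cl2 (5 mol%), aq. K3PO4, DMF, rt
Reagents that add atoms: none
Why: 9-BBN should hydroborate only the monosubstituted vinyl group of linalool (anti-Markovnikov), and the primary alkylborane should undergo B-alkyl Suzuki–Miyaura coupling at the C–I bond in preference to C–Br, forming C4–C4a while the carbinol stereocentre, which carries no reacting bond, is retained.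

Step 5
Reactants: 8 (3R)-1-[2-bromo-3,4-dimethyl-5-(triisopropylsilyloxy)phenyl]-3,7-dimethyloct-6-en-3-ol
Product: 9 (2R)-2,7,8-trimethyl-2-(4-methylpent-3-en-1-yl)-6-(triisopropylsilyloxy)chroman
Conditions: Pd(OAc)2 (3 mol%), 2-(di-tert-butylphosphino)-1,1'-binaphthyl (4 mol%), Cs2CO3, toluene, 80 °C
Reagents that add atoms: none
Why: Buchwald-type Pd-catalysed intramolecular O-arylation of an aryl bromide by a tertiary alcohol (no β-hydrogen on the alkoxide, so C–O reductive elimination is the only outlet) should close the six-membered ring at O1–C8a; the carbinol C–O bond is not broken, so the R centre of linalool becomes (2R).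

Step 6
Reactants: 9 (2R)-2,7,8-trimethyl-2-(4-methylpent-3-en-1-yl)-6-(triisopropylsilyloxy)chroman
Product: 10 (2E)-2-methyl-5-[(2R)-2,7,8-trimethyl-6-(triisopropylsilyloxy)chroman-2-yl]pent-2-en-1-ol
Conditions: SeO2 (0.3 equiv), t-BuOOH, salicylic acid (cat.), CH2Cl2, 0 °C → rt; then NaBH4, MeOH, 0 °C
Reagents that add atoms: tert-butyl hydroperoxide, CC(C)(C)OO (stoichiometric oxygen source); SeO2, O=[Se]=O (transfers the oxygen atom)
Why: Sharpless SeO2/t-BuOOH allylic oxidation (ene reaction, then 2,3-sigmatropic shift) should hydroxylate the E-methyl group of the only trisubstituted olefin, and the borohydride quench returns any over-oxidised enal to 10.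

Step 7
Reactants: 10 (2E)-2-methyl-5-[(2R)-2,7,8-trimethyl-6-(triisopropylsilyloxy)chroman-2-yl]pent-2-en-1-ol
Product: 11 (2R)-2-[(3E)-5-bromo-4-methylpent-3-en-1-yl]-2,7,8-trimethyl-6-(triisopropylsilyloxy)chroman
Conditions: CBr4, PPh3, CH2Cl2, −20 → 0 °C
Reagents that add atoms: carbon tetrabromide, BrC(Br)(Br)Br
Why: Appel bromination converts the primary allylic alcohol into the bromide under neutral conditions by SN2 at CH2, so the E olefin should be kept.

Step 8
Reactants: 12 (2E,6E,10E)-geranylgeraniol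
Product: 14 (2E,6E,10E)-geranylgeranyl phenyl sulfone, via geranylgeranyl bromide 13 (not isolated)
Conditions: PBr3, Et2O, −10 °C; then PhSO2Na, DMF, rt
Reagents that add atoms: sodium benzenesulfinate, [Na+].[O-]S(=O)c1ccccc1
Why: PBr3 gives the primary allylic bromide and S-alkylation of benzenesulfinate (SN2) should give the allylic sulfone with all E olefins preserved.

Step 9
Reactants: 14 (2E,6E,10E)-geranylgeranyl phenyl sulfone
Product: 16 (2E,6E,10E,14E)-2,6,10,14-tetramethyl-16-(phenylsulfonyl)hexadeca-2,6,10,14-tetraenal, via allylic alcohol 15 (not isolated)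
Conditions: SeO2 (cat.), t-BuOOH, salicylic acid (cat.), CH2Cl2, 0 °C → rt (partial conversion, 14 recycled); then MnO2, CH2Cl2, rt
Reagents that add atoms: tert-butyl hydroperoxide, CC(C)(C)OO (stoichiometric oxygen source); SeO2, O=[Se]=O (transfers the oxygen atom)
Why: SeO2/t-BuOOH allylic oxidation should prefer the E-methyl of the terminal isopropylidene unit (the olefin next to the sulfone is deactivated, the internal ones are more hindered), and MnO2 oxidises only the allylic alcohol, converging alcohol and enal to the E-enal.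

Step 10
Reactants: 16 (2E,6E,10E,14E)-2,6,10,14-tetramethyl-16-(phenylsulfonyl)hexadeca-2,6,10,14-tetraenal
Product: 17 [(2E,6E,10E,14E)-3,7,11,15-tetramethylheptadeca-2,6,10,14,16-pentaen-1-yl] phenyl sulfone
Conditions: Ph3PCH3Br, KN(SiMe3)2, THF, 0 °C; ylide added to 16, THF, −78 → 0 °C
Reagents that add atoms: methyltriphenylphosphonium bromide, C[P+](c1ccccc1)(c1ccccc1)c1ccccc1.[Br-]
Why: Wittig methylenation of the enal gives the terminal 1,3-diene, and adding the ylide to the aldehyde at −78 °C should let carbonyl addition outrun proton abstraction from the allylic sulfone.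

Step 11
Reactants: 17 [(2E,6E,10E,14E)-3,7,11,15-tetramethylheptadeca-2,6,10,14,16-pentaen-1-yl] phenyl sulfone
Product: 19 (3E,7E,11E,15E)-3,7,11,15-tetramethyl-17-(phenylsulfonyl)heptadeca-3,7,11,15-tetraen-1-ol, via B-alkyl-9-BBN adduct 18 (not isolated)
Conditions: 9-BBN-H (1.1 equiv), THF, 0 °C → rt; then aq. NaOH, H2O2, 0 °C
Reagents that add atoms: hydrogen peroxide, OO
Why: Hydroboration–oxidation with 9-BBN should attack only the monosubstituted terminus of the diene (boron on the terminal CH2; trisubstituted olefins and sulfone inert), giving the homoallylic primary alcohol whose carbinol carbon is the future C22'.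

Step 12
Reactants: 19 (3E,7E,11E,15E)-3,7,11,15-tetramethyl-17-(phenylsulfonyl)heptadeca-3,7,11,15-tetraen-1-ol; 11 (2R)-2-[(3E)-5-bromo-4-methylpent-3-en-1-yl]-2,7,8-trimethyl-6-(triisopropylsilyloxy)chroman
Product: 21 (2R)-2-[(3E,7E,11E,15E,19E)-22-hydroxy-4,8,12,16,20-pentamethyl-6-(phenylsulfonyl)docosa-3,7,11,15,19-pentaen-1-yl]-2,7,8-trimethyl-6-(triisopropylsilyloxy)chroman (both epimers at C6'), via dilithiated sulfone 20 (not isolated)
Conditions: 19, n-BuLi (2.1 equiv), THF/DMPU, −78 °C; then 11, −78 → −20 °C; aq. NH4Cl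
Reagents that add atoms: none
Why: Biellmann-type sulfone alkylation, in which the α-sulfonyl carbanion of the dilithio species (far more nucleophilic than the lithium alkoxide) displaces the allylic bromide by SN2 to form C5'–C6'; the new sulfonyl-bearing centre forms unselectively and is erased in step 13.

Step 13
Reactants: 21 (2R)-2-[(3E,7E,11E,15E,19E)-22-hydroxy-4,8,12,16,20-pentamethyl-6-(phenylsulfonyl)docosa-3,7,11,15,19-pentaen-1-yl]-2,7,8-trimethyl-6-(triisopropylsilyloxy)chroman
Product: 22 (3E,7E,11E,15E,19E)-3,7,11,15,19-pentamethyl-22-[(2R)-2,7,8-trimethyl-6-(triisopropylsilyloxy)chroman-2-yl]docosa-3,7,11,15,19-pentaen-1-ol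
Conditions: Pd(dppp)Cl2 (10 mol%), LiEt3BH, THF, 0 °C
Reagents that add atoms: none
Why: Pd-catalysed reductive desulfonylation of an allylic sulfone with LiEt3BH delivers hydride to the less substituted terminus of the π-allyl intermediate, so the C7'=C8' olefin should keep its position and E geometry.

Step 14
Reactants: 22 (3E,7E,11E,15E,19E)-3,7,11,15,19-pentamethyl-22-[(2R)-2,7,8-trimethyl-6-(triisopropylsilyloxy)chroman-2-yl]docosa-3,7,11,15,19-pentaen-1-ol
Product: 23 (2R)-2-[(3E,7E,11E,15E,19E)-22-iodo-4,8,12,16,20-pentamethyldocosa-3,7,11,15,19-pentaen-1-yl]-2,7,8-trimethyl-6-(triisopropylsilyloxy)chroman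
Conditions: I2, PPh3, imidazole, CH2Cl2, 0 °C → rt, dark
Reagents that add atoms: iodine, II
Why: Appel-type iodination (Garegg–Samuelsson conditions) converts the primary alcohol into the iodide by SN2 under neutral conditions that the polyene and the silyl ether should tolerate.

Step 15
Reactants: 24 geranyl bromide
Product: 26 (5E)-6,10-dimethylundeca-5,9-dien-1-yne, via silylalkyne 25 (not isolated)
Conditions: 1-(trimethylsilyl)propyne, n-BuLi, THF, −78 → −20 °C; then 24, −78 → 0 °C; then K2CO3, MeOH, rt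
Reagents that add atoms: 1-(trimethylsilyl)propyne, CC#C[Si](C)(C)C
Why: Propargylic lithiation of the silylpropyne and SN2 alkylation by the allylic bromide (Corey–Kirst homologation), followed by protodesilylation, should give the terminal alkyne with the E olefin intact.

Step 16
Reactants: 26 (5E)-6,10-dimethylundeca-5,9-dien-1-yne; 23 (2R)-2-[(3E,7E,11E,15E,19E)-22-iodo-4,8,12,16,20-pentamethyldocosa-3,7,11,15,19-pentaen-1-yl]-2,7,8-trimethyl-6-(triisopropylsilyloxy)chroman
Product: 29 (2R)-2,7,8-trimethyl-2-[(3E,7E,11E,15E,19E,23E,27E)-4,8,12,16,20,24,28,32-octamethyltritriaconta-3,7,11,15,19,23,27,31-octaen-1-yl]-6-(triisopropylsilyloxy)chroman, via alkenyldimethylalane 27 (not isolated), via alkenylzinc bromide 28 (not isolated)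
Conditions: 26 (1.5 equiv), AlMe3, Cp2ZrCl2 (0.25 equiv), CH2Cl2, 0 °C → rt; volatiles removed in vacuo; ZnBr2, THF, 0 °C; then 23, Pd2(dba)3 (2 mol%), tricyclopentylphosphine (8 mol%), N-methylimidazole, THF/NMP, 80 °C
Reagents that add atoms: trimethylaluminium, C[Al](C)C
Why: Cp2ZrCl2/AlMe3 adds CH3–Al syn across the terminal alkyne of 26 (Negishi carboalumination; the two trisubstituted olefins are inert), putting CH3 on the internal carbon C24' and Al on the terminal CH C23', after which Al-to-Zn exchange gives alkenylzinc 28 and a zerovalent Pd/trialkylphosphine catalyst inserts into the C22'–I bond of 23 (SN2-type oxidative addition), accepts the alkenyl group and reductively eliminates to form C22'–C23'. The closest known reaction types are the one-pot carboalumination/Pd cross-coupling of alkenylalanes through zinc and the Pd/trialkylphosphine Negishi coupling of alkenylzinc halides with unactivated primary alkyl iodides. No ring is closed and no stereocentre is formed; the only new stereo-element is the E-C23'=C24' double bond, fixed by the syn carbometalation and carried through the coupling with retention. The step needs methyl delivery to the internal alkyne carbon (secured by the unhindered terminal alkyne), transfer of the alkenyl and not a methyl group to Pd (sp2 groups transmetalate faster, and excess AlMe3 is pumped off first), and coupling faster than β-hydride elimination of the homoallylic alkyl–Pd (bulky electron-rich phosphine, N-methylimidazole); one flask thus installs the last methyl branch, the last E olefin and the C14 tail and completes the C53 skeleton.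

Step 17
Reactants: 29 (2R)-2,7,8-trimethyl-2-[(3E,7E,11E,15E,19E,23E,27E)-4,8,12,16,20,24,28,32-octamethyltritriaconta-3,7,11,15,19,23,27,31-octaen-1-yl]-6-(triisopropylsilyloxy)chroman
Product: 30 plastochromanol 8
Conditions: Bu4NF, THF, 0 °C, argon; aq. NH4Cl
Reagents that add atoms: none
Why: Fluoride-induced cleavage of the aryl silyl ether (Si–F bond formation) should free the phenol without touching the polyene or C2.

**Compound list**

1 | 4-amino-2,3-dimethylphenol | Cc1c(C)c(N)ccc1O | starting material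
2 | 2,3-dimethyl-4-(triisopropylsilyloxy)aniline | Cc1c(C)c(N)ccc1O[Si](C(C)C)(C(C)C)C(C)C | intermediate
3 | 6-iodo-2,3-dimethyl-4-(triisopropylsilyloxy)aniline | Cc1c(C)c(N)c(I)cc1O[Si](C(C)C)(C(C)C)C(C)C | intermediate
4 | 6-iodo-2,3-dimethyl-4-(triisopropylsilyloxy)benzenediazonium bromide | Cc1c(C)c([N+]#N)c(I)cc1O[Si](C(C)C)(C(C)C)C(C)C.[Br-] | intermediate (not isolated)
5 | (4-bromo-5-iodo-2,3-dimethylphenoxy)triisopropylsilane | Cc1c(C)c(Br)c(I)cc1O[Si](C(C)C)(C(C)C)C(C)C | intermediate
6 | (R)-(−)-linalool, (3R)-3,7-dimethylocta-1,6-dien-3-ol | C=C[C@](C)(O)CCC=C(C)C | starting material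
7 | B-[(3S)-3-hydroxy-3,7-dimethyloct-6-en-1-yl]-9-borabicyclo[3.3.1]nonane (same spatial arrangement as 6; the descriptor changes only because boron ranks below carbon) | CC(C)=CCC[C@@](C)(O)CCB1C2CCCC1CCC2 | intermediate (not isolated)
8 | (3R)-1-[2-bromo-3,4-dimethyl-5-(triisopropylsilyloxy)phenyl]-3,7-dimethyloct-6-en-3-ol | CC(C)=CCC[C@@](C)(O)CCc1cc(O[Si](C(C)C)(C(C)C)C(C)C)c(C)c(C)c1Br | intermediate
9 | (2R)-2,7,8-trimethyl-2-(4-methylpent-3-en-1-yl)-6-(triisopropylsilyloxy)chroman | CC(C)=CCC[C@]1(C)CCc2cc(O[Si](C(C)C)(C(C)C)C(C)C)c(C)c(C)c2O1 | intermediate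
10 | (2E)-2-methyl-5-[(2R)-2,7,8-trimethyl-6-(triisopropylsilyloxy)chroman-2-yl]pent-2-en-1-ol | OC/C(C)=C/CC[C@]1(C)CCc2cc(O[Si](C(C)C)(C(C)C)C(C)C)c(C)c(C)c2O1 | intermediate
11 | (2R)-2-[(3E)-5-bromo-4-methylpent-3-en-1-yl]-2,7,8-trimethyl-6-(triisopropylsilyloxy)chroman | BrC/C(C)=C/CC[C@]1(C)CCc2cc(O[Si](C(C)C)(C(C)C)C(C)C)c(C)c(C)c2O1 | intermediate
12 | (2E,6E,10E)-geranylgeraniol | CC(C)=CCC/C(C)=C/CC/C(C)=C/CC/C(C)=C/CO | starting material
13 | (2E,6E,10E)-geranylgeranyl bromide | CC(C)=CCC/C(C)=C/CC/C(C)=C/CC/C(C)=C/CBr | intermediate (not isolated)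
14 | (2E,6E,10E)-geranylgeranyl phenyl sulfone | CC(C)=CCC/C(C)=C/CC/C(C)=C/CC/C(C)=C/CS(=O)(=O)c1ccccc1 | intermediate
15 | (2E,6E,10E,14E)-2,6,10,14-tetramethyl-16-(phenylsulfonyl)hexadeca-2,6,10,14-tetraen-1-ol | OC/C(C)=C/CC/C(C)=C/CC/C(C)=C/CC/C(C)=C/CS(=O)(=O)c1ccccc1 | intermediate (not isolated)
16 | (2E,6E,10E,14E)-2,6,10,14-tetramethyl-16-(phenylsulfonyl)hexadeca-2,6,10,14-tetraenal | O=C/C(C)=C/CC/C(C)=C/CC/C(C)=C/CC/C(C)=C/CS(=O)(=O)c1ccccc1 | intermediate
17 | [(2E,6E,10E,14E)-3,7,11,15-tetramethylheptadeca-2,6,10,14,16-pentaen-1-yl] phenyl sulfone | C=C/C(C)=C/CC/C(C)=C/CC/C(C)=C/CC/C(C)=C/CS(=O)(=O)c1ccccc1 | intermediate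
18 | B-[(3E,7E,11E,15E)-3,7,11,15-tetramethyl-17-(phenylsulfonyl)heptadeca-3,7,11,15-tetraen-1-yl]-9-borabicyclo[3.3.1]nonane | B1(CC/C(C)=C/CC/C(C)=C/CC/C(C)=C/CC/C(C)=C/CS(=O)(=O)c3ccccc3)C2CCCC1CCC2 | intermediate (not isolated)
19 | (3E,7E,11E,15E)-3,7,11,15-tetramethyl-17-(phenylsulfonyl)heptadeca-3,7,11,15-tetraen-1-ol | OCC/C(C)=C/CC/C(C)=C/CC/C(C)=C/CC/C(C)=C/CS(=O)(=O)c1ccccc1 | intermediate
20 | O,C-dilithio derivative of 19 (lithium alkoxide, lithium on the sulfonyl-bearing carbon) | [Li]OCC/C(C)=C/CC/C(C)=C/CC/C(C)=C/CC/C(C)=C/C([Li])S(=O)(=O)c1ccccc1 | intermediate (not isolated)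
21 | (2R)-2-[(3E,7E,11E,15E,19E)-22-hydroxy-4,8,12,16,20-pentamethyl-6-(phenylsulfonyl)docosa-3,7,11,15,19-pentaen-1-yl]-2,7,8-trimethyl-6-(triisopropylsilyloxy)chroman, both epimers at C6' | OCC/C(C)=C/CC/C(C)=C/CC/C(C)=C/CC/C(C)=C/C(S(=O)(=O)c1ccccc1)C/C(C)=C/CC[C@]2(C)CCc3cc(O[Si](C(C)C)(C(C)C)C(C)C)c(C)c(C)c3O2 | intermediate
22 | (3E,7E,11E,15E,19E)-3,7,11,15,19-pentamethyl-22-[(2R)-2,7,8-trimethyl-6-(triisopropylsilyloxy)chroman-2-yl]docosa-3,7,11,15,19-pentaen-1-ol | OCC/C(C)=C/CC/C(C)=C/CC/C(C)=C/CC/C(C)=C/CC/C(C)=C/CC[C@]1(C)CCc2cc(O[Si](C(C)C)(C(C)C)C(C)C)c(C)c(C)c2O1 | intermediate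
23 | (2R)-2-[(3E,7E,11E,15E,19E)-22-iodo-4,8,12,16,20-pentamethyldocosa-3,7,11,15,19-pentaen-1-yl]-2,7,8-trimethyl-6-(triisopropylsilyloxy)chroman | ICC/C(C)=C/CC/C(C)=C/CC/C(C)=C/CC/C(C)=C/CC/C(C)=C/CC[C@]1(C)CCc2cc(O[Si](C(C)C)(C(C)C)C(C)C)c(C)c(C)c2O1 | intermediate
24 | geranyl bromide, (2E)-1-bromo-3,7-dimethylocta-2,6-diene | CC(C)=CCC/C(C)=C/CBr | starting material
25 | [(5E)-6,10-dimethylundeca-5,9-dien-1-yn-1-yl]trimethylsilane | CC(C)=CCC/C(C)=C/CCC#C[Si](C)(C)C | intermediate (not isolated)
26 | (5E)-6,10-dimethylundeca-5,9-dien-1-yne | CC(C)=CCC/C(C)=C/CCC#C | intermediate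
27 | dimethyl[(1E,5E)-2,6,10-trimethylundeca-1,5,9-trien-1-yl]alane | CC(C)=CCC/C(C)=C/CC/C(C)=C/[Al](C)C | intermediate (not isolated)
28 | [(1E,5E)-2,6,10-trimethylundeca-1,5,9-trien-1-yl]zinc bromide | CC(C)=CCC/C(C)=C/CC/C(C)=C/[Zn]Br | intermediate (not isolated)
29 | (2R)-2,7,8-trimethyl-2-[(3E,7E,11E,15E,19E,23E,27E)-4,8,12,16,20,24,28,32-octamethyltritriaconta-3,7,11,15,19,23,27,31-octaen-1-yl]-6-(triisopropylsilyloxy)chroman | CC(C)=CCC/C(C)=C/CC/C(C)=C/CC/C(C)=C/CC/C(C)=C/CC/C(C)=C/CC/C(C)=C/CC/C(C)=C/CC[C@]1(C)CCc2cc(O[Si](C(C)C)(C(C)C)C(C)C)c(C)c(C)c2O1 | intermediate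
30 | plastochromanol 8, (2R)-2,7,8-trimethyl-2-[(3E,7E,11E,15E,19E,23E,27E)-4,8,12,16,20,24,28,32-octamethyltritriaconta-3,7,11,15,19,23,27,31-octaen-1-yl]chroman-6-ol | CC(C)=CCC/C(C)=C/CC/C(C)=C/CC/C(C)=C/CC/C(C)=C/CC/C(C)=C/CC/C(C)=C/CC/C(C)=C/CC[C@]1(C)CCc2cc(O)c(C)c(C)c2O1 | target

**Step count and risks**

Total step count: 17. Longest linear sequence: 12 steps (steps 1–7, 12–14, 16, 17, from 4-amino-2,3-dimethylphenol).

Steps most likely to fail:

1. Step 16. The alkyl–Pd species formed from 23 is homoallylic, so β-hydride elimination to a conjugated diene may outrun the slow alkenyl transfer from a zinc/aluminium mixture, and residual metal–CH3 groups may transfer methyl in place of the alkenyl group. The fallback reverses the polarity and uses only established couplings; it sets out from 26 and 23 and comes back at 29. Alkyne 26 would be methylaluminated as in step 16 (through 27) and the alane quenched with I2 (THF, −30 °C) to give the isolable alkenyl iodide (1E,5E)-1-iodo-2,6,10-trimethylundeca-1,5,9-triene F1. Iodide 23 would be converted by direct zinc insertion (Zn dust, LiCl, THF, 40 °C) into the homoallylic alkylzinc iodide F2. F1 and F2 would then be joined by a Negishi coupling (Pd(DPEphos)Cl2 cat., THF, rt), the alkylzinc/alkenyl iodide pairing established for 1,5-diene oligoisoprenoids, to give 29.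

2. Step 9. The ene reaction may not distinguish the terminal isopropylidene olefin from the two internal trisubstituted olefins, and over-oxidation at low conversion may erode material. The fallback replaces allylic oxidation by terminal olefin cleavage and re-olefination; it sets out from 14 and comes back at 16. Sulfone 14 would be treated with N-bromosuccinimide in aqueous THF at 0 °C (van Tamelen conditions, which favour the terminal olefin of a polyprenyl chain) to give the terminal bromohydrin 14-bromo-15-hydroxy-14,15-dihydrogeranylgeranyl phenyl sulfone F3. K2CO3 in MeOH would close it to the terminal epoxide 14,15-epoxy-14,15-dihydrogeranylgeranyl phenyl sulfone F4. Periodic acid (HIO4, THF/Et2O, 0 °C) would cleave the epoxide to the trisnor aldehyde (4E,8E,12E)-4,8,12-trimethyl-14-(phenylsulfonyl)tetradeca-4,8,12-trienal F5. An E-selective Wittig reaction of F5 with the stabilised ylide 2-(triphenylphosphoranylidene)propanal (toluene, 90 °C) would return to enal 16.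

3. Step 4. The tertiary hydroxyl next to the new C–B bond may tie the borane up as a cyclic borinate (slow transmetalation, protodeboronation), and a sluggish coupling may erode the iodine-over-bromine discrimination. The fallback forms C4–C4a by a Heck reaction and sets the oxidation level afterwards; it sets out from 5 and 6 and comes back at 8. Aryl iodide 5 and linalool 6 (Pd(OAc)2 cat., Ag2CO3, DMF, 60 °C; the tertiary allylic alcohol has no carbinol hydrogen, so β-hydride elimination can only give the styrene) would give the styrenyl carbinol (1E,3R)-1-[2-bromo-3,4-dimethyl-5-(triisopropylsilyloxy)phenyl]-3,7-dimethylocta-1,6-dien-3-ol F6. Its disubstituted olefin would be reduced chemoselectively with diimide (2-nitrobenzenesulfonyl hydrazide, Et3N, CH2Cl2, rt), which leaves the trisubstituted olefin and the C–Br bond, to return to 8.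

**Further compounds**

F1 | step 16 | (1E,5E)-1-iodo-2,6,10-trimethylundeca-1,5,9-triene | CC(C)=CCC/C(C)=C/CC/C(C)=C/I
F2 | step 16 | homoallylic alkylzinc iodide from 23, [(3E,7E,11E,15E,19E)-3,7,11,15,19-pentamethyl-22-[(2R)-2,7,8-trimethyl-6-(triisopropylsilyloxy)chroman-2-yl]docosa-3,7,11,15,19-pentaen-1-yl]zinc iodide | I[Zn]CC/C(C)=C/CC/C(C)=C/CC/C(C)=C/CC/C(C)=C/CC/C(C)=C/CC[C@]1(C)CCc2cc(O[Si](C(C)C)(C(C)C)C(C)C)c(C)c(C)c2O1
F3 | step 9 | 14-bromo-15-hydroxy-14,15-dihydrogeranylgeranyl phenyl sulfone (racemic at C14) | CC(C)(O)C(Br)CC/C(C)=C/CC/C(C)=C/CC/C(C)=C/CS(=O)(=O)c1ccccc1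
F4 | step 9 | 14,15-epoxy-14,15-dihydrogeranylgeranyl phenyl sulfone (racemic) | CC1(C)OC1CC/C(C)=C/CC/C(C)=C/CC/C(C)=C/CS(=O)(=O)c1ccccc1
F5 | step 9 | (4E,8E,12E)-4,8,12-trimethyl-14-(phenylsulfonyl)tetradeca-4,8,12-trienal | O=CCC/C(C)=C/CC/C(C)=C/CC/C(C)=C/CS(=O)(=O)c1ccccc1
F6 | step 4 | (1E,3R)-1-[2-bromo-3,4-dimethyl-5-(triisopropylsilyloxy)phenyl]-3,7-dimethylocta-1,6-dien-3-ol | CC(C)=CCC[C@@](C)(O)/C=C/c1cc(O[Si](C(C)C)(C(C)C)C(C)C)c(C)c(C)c1Br
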